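**Retrosynthetic overview**
1. Target 25 comes from global hydrogenolysis of the benzyl-protected, C8'-brominated digallate 24, which comes from double galloylation of dimer diol 22 (allyl ether of 20 removed).
2. The interflavan C4–C6' bond of 20 comes from a Lewis-acid Friedel–Crafts union of the upper flavan-4-ol 16 with C8-brominated, benzylated (−)-epicatechin 19 (lower unit from the chiral pool).
3. The upper unit comes from the key annulation: the C2 alkoxide of acyclic Weinreb amide 12 adds to 3,5-bis(benzyloxy)benzyne (O1–C8a) and the resulting C4a carbanion closes ring C on the C4 acyl carbon (C4–C4a). Amide 12 comes from an Evans syn-glycolate aldol that sets C2 and C3.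
4. Enabling feature: ring A is a 1,3,5-trioxygenated benzene whose O5 flanks C4a. This polarises the C4a≡C8a aryne so that O1 bonds to C8a and the carbanion sits on C4a; O1 and C4 are 1,3-related on the C2–C3–C4 chain, so the closure gives the six-membered ring C.
5. Ring order: ring B and the galloyl rings are bought; upper ring A arrives intact as the aryne and ring C closes onto it in step 6; lower rings A, B and C come from (−)-epicatechin; the two flavan units are joined in step 10.

Key step: step 6

Remark: alcohol 16 is drawn as the expected 3,4-cis epimer; its C4 configuration is immaterial because C4 is ionised in step 10.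

Step 1
Reactants: 1 3,5-bis(benzyloxy)phenol
Product: 2 3,5-bis(benzyloxy)-2-bromophenol
Conditions: NBS (1.0 equiv), i-Pr2NH (0.1 equiv), CH2Cl2, 0 °C
Reagents that add atoms: N-bromosuccinimide O=C1CCC(=O)N1Br
Why: Amine-catalysed electrophilic aromatic bromination with NBS should deliver bromine ortho to the free hydroxyl of the symmetrical phenol (both ortho sites are equivalent), which is the position needed for the silyl triflate.

Step 2
Reactants: 2 3,5-bis(benzyloxy)-2-bromophenol
Product: 5 3,5-bis(benzyloxy)-2-(trimethylsilyl)phenyl trifluoromethanesulfonate, via aryl trimethylsilyl ether 3 (not isolated), via lithium silylphenolate 4 (not isolated)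
Conditions: HMDS, THF, 65 °C, then evaporate; n-BuLi, THF, −78 °C; Tf2O, −78 °C → rt
Reagents that add atoms: hexamethyldisilazane C[Si](C)(C)N[Si](C)(C)C; trifluoromethanesulfonic anhydride O=S(=O)(OS(=O)(=O)C(F)(F)F)C(F)(F)F
Why: This is the standard one-flask route to 2-silylaryl triflates, namely O-silylation, bromine–lithium exchange with 1,3-O-to-C silyl migration (retro-Brook rearrangement) and O-triflation, and the benzyl ethers should tolerate n-BuLi at −78 °C.

Step 3
Reactants: 6 (prop-2-en-1-yloxy)acetic acid; 7 (4S)-4-benzyl-1,3-oxazolidin-2-one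
Product: 8 (4S)-4-benzyl-3-[(prop-2-en-1-yloxy)acetyl]-1,3-oxazolidin-2-one
Conditions: DCC, DMAP (cat.), CH2Cl2, 0 °C → rt
Reagents that add atoms: none
Why: Carbodiimide-mediated N-acylation (Steglich-type coupling) of the oxazolidinone by the alkoxyacetic acid is a routine entry to the Evans glycolate imide and creates no stereocentre.

Step 4
Reactants: 8 (4S)-4-benzyl-3-[(prop-2-en-1-yloxy)acetyl]-1,3-oxazolidin-2-one; 9 3,4-bis(benzyloxy)benzaldehyde
Product: 11 (4S)-4-benzyl-3-[(2S,3R)-3-[3,4-bis(benzyloxy)phenyl]-3-hydroxy-2-(prop-2-en-1-yloxy)propanoyl]-1,3-oxazolidin-2-one, via dibutylboron Z-enolate 10 (not isolated)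
Conditions: n-Bu2BOTf, Et3N, CH2Cl2, −78 → 0 °C; 9, −78 → 0 °C; pH 7 buffer, MeOH, H2O2, 0 °C
Reagents that add atoms: none
Why: In this Evans syn-aldol reaction the Z-boron enolate 10 adds to the aldehyde through a chair Zimmerman–Traxler transition state on the face away from the benzyl group of the (S)-auxiliary, which should set the benzylic carbinol carbon (future flavan C2, R) and the allyloxy-bearing carbon (future flavan C3) in the syn relation that becomes 2,3-cis.

Step 5
Reactants: 11 syn-aldol imide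
Product: 12 (2S,3R)-3-[3,4-bis(benzyloxy)phenyl]-3-hydroxy-N-methoxy-N-methyl-2-(prop-2-en-1-yloxy)propanamide
Conditions: MeNHOMe·HCl, AlMe3, CH2Cl2, −20 → 0 °C; aqueous potassium sodium tartrate
Reagents that add atoms: N,O-dimethylhydroxylamine hydrochloride CNOC.Cl
Why: Transamidation of the N-acyloxazolidinone by the aluminium amide of N,O-dimethylhydroxylamine (Weinreb amide formation), assisted by the free β-hydroxyl, should release the auxiliary without touching either stereocentre.

Step 6
Reactants: 12 β-hydroxy Weinreb amide; 5 3,5-bis(benzyloxy)-2-(trimethylsilyl)phenyl trifluoromethanesulfonate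
Product: 15 (2R,3S)-5,7-bis(benzyloxy)-2-[3,4-bis(benzyloxy)phenyl]-3-(prop-2-en-1-yloxy)-2,3-dihydro-4H-chromen-4-one (2,3-cis), via 3,5-bis(benzyloxy)benzyne 13 (not isolated), via potassium hemiaminal alkoxide 14 (not isolated)
Conditions: KH (1.05 equiv), 18-crown-6, THF, −20 °C; then 5 (1.3 equiv), KF (3 equiv), 0 °C → rt; AcOH, THF, −20 °C, then pH 7 buffer
Reagents that add atoms: none
Why: Proposed new method: the potassium alkoxide of 12 (O1 on C2) should add to aryne 13 at the carbon that becomes C8a, meta to the flanking benzyloxy group (future O5), because that oxygen polarises the triple bond and stabilises the ortho carbanion inductively; the carbanion therefore appears at C4a and adds to the C4 amide carbonyl to give hemiaminal alkoxide 14, which should release ketone 15 only on the acidic quench, so the epimerisable C3–H next to the ketone is not exposed to alkoxide. The closest known reaction type is the fluoride-induced aryne annulation of salicylate esters to xanthones and of ortho-hydroxychalcones to 9-substituted xanthenes (oxa-arylation followed by intramolecular trapping of the aryl anion), extended here from phenoxides to an aliphatic β-alkoxide with a tertiary amide as acyl acceptor. Ring C closes by 6-exo-trig addition of C4a to C4 after the intermolecular O1–C8a bond formation, and ring A arrives intact as the aryne. No new stereocentre persists (C4 ends as a carbonyl), and C2 and C3 from step 4 should be retained because no bond to them is broken and the amide α-proton is too weakly acidic for the alkoxide. The step needs regioselectivity in the aryne addition, secured by the 3-alkoxy substituent of the aryne, and chemoselectivity of the aryl anion for carbonyl addition over protonation, secured by the six-membered transition state, the aprotic medium and the use of KH, which leaves no amine conjugate acid.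

Step 7
Reactants: 15 2,3-cis-3-allyloxyflavan-4-one
Product: 16 (2R,3R,4R)-5,7-bis(benzyloxy)-2-[3,4-bis(benzyloxy)phenyl]-3-(prop-2-en-1-yloxy)-3,4-dihydro-2H-chromen-4-ol
Conditions: NaBH4, CeCl3·7H2O, MeOH/THF, −40 → 0 °C
Reagents that add atoms: none
Why: Luche reduction of the aryl ketone under cold, weakly basic conditions should give the flavan-4-ol without epimerising C3, with hydride arriving anti to the pseudo-axial 3-allyloxy group (3,4-cis alcohol expected).

Step 8
Reactants: 17 (−)-epicatechin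
Product: 18 5,7,3',4'-tetra-O-benzyl-(−)-epicatechin
Conditions: BnBr (4.2 equiv), K2CO3, DMF, 0 °C → rt, argon
Reagents that add atoms: benzyl bromide BrCc1ccccc1
Why: Williamson etherification should benzylate the four phenols selectively, because the secondary 3-hydroxyl is far less acidic, and leaves both stereocentres untouched.

Step 9
Reactants: 18 5,7,3',4'-tetra-O-benzyl-(−)-epicatechin
Product: 19 8-bromo-5,7,3',4'-tetra-O-benzyl-(−)-epicatechin
Conditions: NBS (1.0 equiv), CH2Cl2, −78 °C → rt
Reagents that add atoms: N-bromosuccinimide O=C1CCC(=O)N1Br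
Why: Electrophilic aromatic bromination of ring A should occur at C8, the more reactive free position of 5,7-di-O-benzylflavans, which blocks C8 and leaves C6 as the only nucleophilic site.

Step 10
Reactants: 16 upper flavan-4-ol; 19 8-bromo-5,7,3',4'-tetra-O-benzyl-(−)-epicatechin (3–4 equiv)
Product: 20 3-O-allyl-5,7,3',4'-tetra-O-benzylepicatechin-(4β→6)-8-bromo-5,7,3',4'-tetra-O-benzylepicatechin
Conditions: TMSOTf (cat.), 4 Å molecular sieves, CH2Cl2, −78 → −30 °C
Reagents that add atoms: none
Why: Lewis-acid ionisation of the C4 alcohol (the hydroxyl leaves as water, which the molecular sieves take up) gives the flavan-4-yl cation stabilised by ring A, which undergoes Friedel–Crafts alkylation by C6 of 19 (C8 blocked) on the face anti to the pseudo-axial 3-allyloxy group, as is usual for 2,3-cis flavan electrophiles, so the new C4 stereocentre should be 3,4-trans (4β).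

Step 11
Reactants: 20 allyl-protected dimer
Product: 22 5,7,3',4'-tetra-O-benzylepicatechin-(4β→6)-8-bromo-5,7,3',4'-tetra-O-benzylepicatechin (both 3-hydroxyls free), via prop-1-enyl ether 21 (not isolated)
Conditions: [Ir(cod)(PMePh2)2]PF6 (cat., activated with H2), THF, rt; then p-TsOH·H2O (cat.), THF/H2O, rt
Reagents that add atoms: none
Why: Iridium-catalysed isomerisation of the allyl ether to the prop-1-enyl ether 21 followed by mild acid hydrolysis of this enol ether is a deallylation that should spare the benzyl ethers, the aryl bromide and the interflavan bond.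

Step 12
Reactants: 22 dimer diol; 23 3,4,5-tris(benzyloxy)benzoic acid (3 equiv)
Product: 24 bis[3,4,5-tris(benzyloxy)benzoate] of 22
Conditions: DCC, DMAP, CH2Cl2, rt
Reagents that add atoms: none
Why: Steglich esterification with excess acid should acylate both secondary 3-hydroxyls with retention, since no bond to a stereocentre is broken.

Step 13
Reactants: 24 benzyl-protected bromo digallate
Product: 25 procyanidin B-5 3,3'-di-O-gallate
Conditions: H2 (1 atm), Pd(OH)2 on carbon, Et3N (1 equiv), THF/MeOH/H2O, rt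
Reagents that add atoms: none
Why: Catalytic hydrogenolysis should cleave all fourteen benzyl ethers and the aryl C–Br bond (triethylamine takes up HBr), while the gallate esters and all stereocentres are inert to these conditions.

**Compound list**
1 | 3,5-bis(benzyloxy)phenol | Oc1cc(OCc2ccccc2)cc(OCc2ccccc2)c1 | starting material
2 | 3,5-bis(benzyloxy)-2-bromophenol | Oc1cc(OCc2ccccc2)cc(OCc2ccccc2)c1Br | intermediate
3 | [3,5-bis(benzyloxy)-2-bromophenoxy]trimethylsilane | C[Si](C)(C)Oc1cc(OCc2ccccc2)cc(OCc2ccccc2)c1Br | intermediate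
4 | lithium 3,5-bis(benzyloxy)-2-(trimethylsilyl)phenolate | [Li+].[O-]c1cc(OCc2ccccc2)cc(OCc2ccccc2)c1[Si](C)(C)C | intermediate
5 | 3,5-bis(benzyloxy)-2-(trimethylsilyl)phenyl trifluoromethanesulfonate | C[Si](C)(C)c1c(OCc2ccccc2)cc(OCc2ccccc2)cc1OS(=O)(=O)C(F)(F)F | intermediate
6 | (prop-2-en-1-yloxy)acetic acid | C=CCOCC(=O)O | starting material
7 | (4S)-4-benzyl-1,3-oxazolidin-2-one | O=C1N[C@@H](Cc2ccccc2)CO1 | starting material
8 | (4S)-4-benzyl-3-[(prop-2-en-1-yloxy)acetyl]-1,3-oxazolidin-2-one | C=CCOCC(=O)N1[C@@H](Cc2ccccc2)COC1=O | intermediate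
9 | 3,4-bis(benzyloxy)benzaldehyde | O=Cc1ccc(OCc2ccccc2)c(OCc2ccccc2)c1 | starting material
10 | dibutylboron (Z)-enolate of 8 | C=CCO/C=C(\OB(CCCC)CCCC)N1[C@@H](Cc2ccccc2)COC1=O | intermediate
11 | (4S)-4-benzyl-3-[(2S,3R)-3-[3,4-bis(benzyloxy)phenyl]-3-hydroxy-2-(prop-2-en-1-yloxy)propanoyl]-1,3-oxazolidin-2-one | C=CCO[C@H](C(=O)N1[C@@H](Cc2ccccc2)COC1=O)[C@H](O)c1ccc(OCc2ccccc2)c(OCc2ccccc2)c1 | intermediate
12 | (2S,3R)-3-[3,4-bis(benzyloxy)phenyl]-3-hydroxy-N-methoxy-N-methyl-2-(prop-2-en-1-yloxy)propanamide | C=CCO[C@H](C(=O)N(C)OC)[C@H](O)c1ccc(OCc2ccccc2)c(OCc2ccccc2)c1 | intermediate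
13 | 3,5-bis(benzyloxy)benzyne (1,2-didehydro-3,5-bis(benzyloxy)benzene) | C1#CC(OCc2ccccc2)=CC(OCc2ccccc2)=C1 | intermediate
14 | potassium (2R,3S)-5,7-bis(benzyloxy)-2-[3,4-bis(benzyloxy)phenyl]-4-[methoxy(methyl)amino]-3-(prop-2-en-1-yloxy)-3,4-dihydro-2H-chromen-4-olate (C4 configuration not defined) | C=CCO[C@@H]1C([O-])(N(C)OC)c2c(OCc3ccccc3)cc(OCc3ccccc3)cc2O[C@@H]1c1ccc(OCc2ccccc2)c(OCc2ccccc2)c1.[K+] | intermediate
15 | (2R,3S)-5,7-bis(benzyloxy)-2-[3,4-bis(benzyloxy)phenyl]-3-(prop-2-en-1-yloxy)-2,3-dihydro-4H-chromen-4-one (2,3-cis) | C=CCO[C@@H]1C(=O)c2c(OCc3ccccc3)cc(OCc3ccccc3)cc2O[C@@H]1c1ccc(OCc2ccccc2)c(OCc2ccccc2)c1 | intermediate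
16 | (2R,3R,4R)-5,7-bis(benzyloxy)-2-[3,4-bis(benzyloxy)phenyl]-3-(prop-2-en-1-yloxy)-3,4-dihydro-2H-chromen-4-ol (2,3-cis, 3,4-cis) | C=CCO[C@@H]1[C@H](O)c2c(OCc3ccccc3)cc(OCc3ccccc3)cc2O[C@@H]1c1ccc(OCc2ccccc2)c(OCc2ccccc2)c1 | intermediate
17 | (−)-epicatechin, (2R,3R)-2-(3,4-dihydroxyphenyl)-3,4-dihydro-2H-chromene-3,5,7-triol | O[C@@H]1Cc2c(O)cc(O)cc2O[C@@H]1c1ccc(O)c(O)c1 | starting material
18 | 5,7,3',4'-tetra-O-benzyl-(−)-epicatechin | O[C@@H]1Cc2c(OCc3ccccc3)cc(OCc3ccccc3)cc2O[C@@H]1c1ccc(OCc2ccccc2)c(OCc2ccccc2)c1 | intermediate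
19 | 8-bromo-5,7,3',4'-tetra-O-benzyl-(−)-epicatechin | O[C@@H]1Cc2c(OCc3ccccc3)cc(OCc3ccccc3)c(Br)c2O[C@@H]1c1ccc(OCc2ccccc2)c(OCc2ccccc2)c1 | intermediate
20 | 3-O-allyl-5,7,3',4'-tetra-O-benzylepicatechin-(4β→6)-8-bromo-5,7,3',4'-tetra-O-benzylepicatechin | C=CCO[C@@H]1[C@@H](c2c(OCc3ccccc3)c(Br)c3c(c2OCc2ccccc2)C[C@@H](O)[C@@H](c2ccc(OCc4ccccc4)c(OCc4ccccc4)c2)O3)c2c(OCc3ccccc3)cc(OCc3ccccc3)cc2O[C@@H]1c1ccc(OCc2ccccc2)c(OCc2ccccc2)c1 | intermediate
21 | 3-O-[(E)-prop-1-enyl] analogue of 20 | C/C=C/O[C@@H]1[C@@H](c2c(OCc3ccccc3)c(Br)c3c(c2OCc2ccccc2)C[C@@H](O)[C@@H](c2ccc(OCc4ccccc4)c(OCc4ccccc4)c2)O3)c2c(OCc3ccccc3)cc(OCc3ccccc3)cc2O[C@@H]1c1ccc(OCc2ccccc2)c(OCc2ccccc2)c1 | intermediate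
22 | 5,7,3',4'-tetra-O-benzylepicatechin-(4β→6)-8-bromo-5,7,3',4'-tetra-O-benzylepicatechin (both 3-hydroxyls free) | O[C@@H]1[C@@H](c2c(OCc3ccccc3)c(Br)c3c(c2OCc2ccccc2)C[C@@H](O)[C@@H](c2ccc(OCc4ccccc4)c(OCc4ccccc4)c2)O3)c2c(OCc3ccccc3)cc(OCc3ccccc3)cc2O[C@@H]1c1ccc(OCc2ccccc2)c(OCc2ccccc2)c1 | intermediate
23 | 3,4,5-tris(benzyloxy)benzoic acid | OC(=O)c1cc(OCc2ccccc2)c(OCc2ccccc2)c(OCc2ccccc2)c1 | starting material
24 | 3,3'-bis-O-[3,4,5-tris(benzyloxy)benzoyl] derivative of 22 | O=C(O[C@@H]1[C@@H](c2c(OCc3ccccc3)c(Br)c3c(c2OCc2ccccc2)C[C@@H](OC(=O)c2cc(OCc4ccccc4)c(OCc4ccccc4)c(OCc4ccccc4)c2)[C@@H](c2ccc(OCc4ccccc4)c(OCc4ccccc4)c2)O3)c2c(OCc3ccccc3)cc(OCc3ccccc3)cc2O[C@@H]1c1ccc(OCc2ccccc2)c(OCc2ccccc2)c1)c1cc(OCc2ccccc2)c(OCc2ccccc2)c(OCc2ccccc2)c1 | intermediate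
25 | procyanidin B-5 3,3'-di-O-gallate | O=C(O[C@@H]1[C@@H](c2c(O)cc3c(c2O)C[C@@H](OC(=O)c2cc(O)c(O)c(O)c2)[C@@H](c2ccc(O)c(O)c2)O3)c2c(O)cc(O)cc2O[C@@H]1c1ccc(O)c(O)c1)c1cc(O)c(O)c(O)c1 | target

Total step count: 13. Longest linear sequence: 9 steps (steps 3, 4, 5, 6, 7, 10, 11, 12, 13).

**Steps most likely to fail**

Step 6 (proposed new method). The potassium alkoxide may undergo retro-aldol fragmentation before it meets the aryne. The aryl anion may be protonated (by solvent, by the amide α-position or by a neighbouring benzylic CH2) instead of adding to the carbonyl, which can be followed by β-elimination of the aryloxide. The hemiaminal may collapse early, exposing the ketone to base and epimerising C3. The fallback uses known chemistry and takes the upper unit from the chiral pool. It sets out from 18: O-allylation (NaH, allyl bromide, DMF) should give 3-O-allyl-5,7,3',4'-tetra-O-benzylepicatechin F1. Benzylic oxidation at C4 with DDQ in CH2Cl2 containing 2-ethoxyethanol should give the 4β-(2-ethoxyethoxy) ether F2. TMSOTf-promoted coupling of F2 with 19 comes back to the route at 20.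

Step 10. The cation may be captured by ring A of unreacted 16 (self-condensation to oligomers), because the brominated partner is the weaker nucleophile, and the oxophilic Lewis acid may re-ionise the newly formed interflavan bond and scramble it. The fallback changes the electrophile to a thioether that is inert until a thiophilic activator is added. It sets out from 16: exchange of the 4-hydroxyl with 1,3-benzothiazole-2-thiol (BF3·OEt2 cat., CH2Cl2, −40 °C) should give the 4β-(1,3-benzothiazol-2-ylsulfanyl) derivative F3. Activation of F3 with AgBF4 in the presence of excess 19 (THF, 0 °C) comes back to the route at 20.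

Step 1. Bromination may occur para to the hydroxyl (between the two benzyloxy groups) or twice, giving the wrong silyl triflate regioisomer later. The fallback replaces electrophilic halogenation by directed ortho-metalation. It sets out from 1: isopropyl isocyanate and Et3N should give 3,5-bis(benzyloxy)phenyl N-(propan-2-yl)carbamate F4. N-silylation (TBSOTf, TMEDA), ortho-lithiation (n-BuLi, −78 °C) and TMSCl should give the ortho-silylated carbamate F5. Cleavage of the carbamate with DBU and Et2NH (MeCN, 40 °C) should give 3,5-bis(benzyloxy)-2-(trimethylsilyl)phenol F6, which is triflated in the same flask with PhNTf2 and comes back to the route at 5.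

**Further compounds**
F1 | step 6 | (2R,3R)-5,7-bis(benzyloxy)-2-[3,4-bis(benzyloxy)phenyl]-3-(prop-2-en-1-yloxy)-3,4-dihydro-2H-chromene | C=CCO[C@@H]1Cc2c(OCc3ccccc3)cc(OCc3ccccc3)cc2O[C@@H]1c1ccc(OCc2ccccc2)c(OCc2ccccc2)c1
F2 | step 6 | 4β-(2-ethoxyethoxy) derivative of F1 (2,3-cis, 3,4-trans) | C=CCO[C@@H]1[C@@H](OCCOCC)c2c(OCc3ccccc3)cc(OCc3ccccc3)cc2O[C@@H]1c1ccc(OCc2ccccc2)c(OCc2ccccc2)c1
F3 | step 10 | 4β-(1,3-benzothiazol-2-ylsulfanyl) analogue of 16 (2,3-cis, 3,4-trans) | C=CCO[C@@H]1[C@@H](Sc2nc3ccccc3s2)c2c(OCc3ccccc3)cc(OCc3ccccc3)cc2O[C@@H]1c1ccc(OCc2ccccc2)c(OCc2ccccc2)c1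
F4 | step 1 | 3,5-bis(benzyloxy)phenyl N-(propan-2-yl)carbamate | CC(C)NC(=O)Oc1cc(OCc2ccccc2)cc(OCc2ccccc2)c1
F5 | step 1 | 3,5-bis(benzyloxy)-2-(trimethylsilyl)phenyl N-(propan-2-yl)carbamate | CC(C)NC(=O)Oc1cc(OCc2ccccc2)cc(OCc2ccccc2)c1[Si](C)(C)C
F6 | step 1 | 3,5-bis(benzyloxy)-2-(trimethylsilyl)phenol | Oc1cc(OCc2ccccc2)cc(OCc2ccccc2)c1[Si](C)(C)C
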